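D climbed to a level and stayed there, both in the larch flask at 16 °C and in the cedar flask at 30 °C, and I wanted to know whether green and violet would reach that level in their time.

| flask | X | temperature | remark | time |
|---|---|---|---|---|
| larch | 0.039 M | 16 °C | run made earlier |  |
| cedar | 0.074 M | 30 °C | run made earlier |  |
| green | 0.050 M |  | at 10 °C until 30 h, from then on at 35 °C | 6.0 d |
| violet | 0.030 M |  | at 10 °C throughout | 6.0 d |

larch run (percent of the X charged)

| time / d | D / % | X / % |
|---|---|---|
| 0.333 | 79.6 | 0 |
| 0.500 | 87.3 | 0.4 |
| 0.833 | 91.3 | 0 |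
| 1.67 | 91.8 | 0 |
| 2.50 | 92.1 | 0 |
| 4.00 | 91.5 | 0.3 |

cedar run (percent of the X charged)

| time / h | D / % | X / % |
|---|---|---|
| 2.00 | 89.5 | 0.2 |
| 8.00 | 91.8 | 0 |
| 15.0 | 92.6 | 0.2 |
| 20.0 | 92.5 | 0.4 |
| 25.0 | 92.0 | 0.2 |
| 40.0 | 92.0 | 0.3 |

(scatter of a reading: 0.5 percentage points)

- which of the two ends with the higher amount of D, in percent of the X charged ("neither" if they lie within 2 percentage points) (green / violet / neither)
- D at the end, in percent of the X charged, green
- D at the end, in percent of the X charged, violet



I built the flask up one process at a time. With X going straight to D, D tracks X and ends at 100%. But in larch X read 0% at the first reading while D read 79.6% and was still rising, so I added a slower stage between them, which delays D and leaves its end unchanged. The readings from 1.67 d on in larch and from 20.0 h on in cedar, at different temperatures and charges, lay between 91.5% and 92.5%, so I added a ceiling and froze it at their mean, the plateau, 92.0%.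

With the plateau frozen, the gap below it was the one thing left to follow:

gap at time t = gap at the start × exp(−closing rate × t)

Larch gave a closing rate of 5.79 d⁻¹. Cedar, from one small gap and so roughly, gave 1.81 h⁻¹. Together these read as an activation energy of 105 kJ mol⁻¹, and at 10 °C:

closing rate = 2.30 d⁻¹

The closing half-life, the time in which the gap to the plateau halves at a given temperature, is then ln 2 / closing rate = 0.301 d.

Violet's 6.0 d is far longer than that, about 19.9 half-lives. Green has about 4.15 of them before its bath turns hotter. I therefore expected both flasks at the plateau.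

The forecast said 92% for green, 92% for violet and neither for the comparison, holding that “six days is ample for completion, even allowing for a large error in Ea”.

Green ended at 91.8% and violet at 92.3%, so the answer is neither.

    X ⇌ Q (K = 0.280, k = 3.70 × 10⁻⁶ s⁻¹, Ea = 95.0 kJ mol⁻¹, ΔH = −47.0 kJ mol⁻¹)
    X → E (k = 1.70 × 10⁻⁴ s⁻¹, Ea = 82.0 kJ mol⁻¹)
    Q → E (k = 1.40 × 10⁻⁵ s⁻¹, Ea = 102 kJ mol⁻¹)
    E ⇌ D (K = 12.0, k = 3.00 × 10⁻⁵ s⁻¹, Ea = 100 kJ mol⁻¹, ΔH = −2.00 kJ mol⁻¹)
    (constants at 10 °C)

Violet stopped short of 100% because of the way back from D to E: without that way back the same flask ended at >99.9% instead of 92.3%, so violet's ceiling is an equilibrium between D and E, and its relaxation half-life, both ways together, was 0.247 d, short against the 6.0 d. A neighbour flask, violet repeated at −5 °C, has a closing half-life of 3.63 d by the same reckoning, which allows 1.65 half-lives and puts D at 62.7%; that flask ended at 69.8%, with E at 29.5%.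

Readings and results were computed from invented constants.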